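## Retrosynthetic overview

1. No ring is built. Rings A, B and C and the C2 stereocentre of the target are taken intact from the natural flavanone; only the two ArCH2–C(ring A) bonds (C6–CH2 and C8–CH2) are disconnected.
2. Both disconnections lead to the same electrophile, the o-quinone methide of a 2,3-dihydroxybenzyl alcohol, which comes from 2,3-dihydroxybenzaldehyde by hydride reduction (1 → 2).
3. Forward: 1 → 2; then natural (2S)-pinocembrin 3 and 2 under 254 nm light give o-quinone methide 4, which is captured by 3 at C8 or C6 (mono-adducts 5 and 6) and once more to give target 7.

Assumption: natural (2S)-(−)-pinocembrin 3 is bought with at least 98% ee (checked by chiral HPLC before use), and all catechol solutions are handled under argon.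

## Route

Step 1
Reactants: 1 2,3-dihydroxybenzaldehyde
Product: 2 2,3-dihydroxybenzyl alcohol
Conditions: NaBH4 (0.6 equiv), MeOH, 0 °C, 30 min; AcOH to pH 5; EtOAc extraction
Reagents that add atoms: none
Why: Borohydride reduction of an aryl aldehyde (hydride addition to C=O) is fast and chemoselective at 0 °C, the phenols are untouched, and work-up at pH 5 frees the catechol from borate without acid-induced self-condensation of the salicyl-type alcohol; no stereocentre is involved.

Step 2
Reactants: 3 (2S)-pinocembrin; 2 2,3-dihydroxybenzyl alcohol
Product: 7 (2S)-6,8-bis(2,3-dihydroxybenzyl)-5,7-dihydroxyflavanone, via o-quinone methide 4 (not isolated), via 8-monobenzyl flavanone 5 (not isolated), via 6-monobenzyl flavanone 6 (not isolated)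
Conditions: hν (254 nm, low-pressure mercury lamp, FEP-coil flow reactor), 2 (10 equiv), MeCN/H2O 1:1, NaH2PO4/Na2HPO4 (25 mM, pH 6.5), Ar, 10 °C, [3] = 5 mM, recirculated until 5 and 6 are consumed; pH 4, EtOAc; C18 chromatography
Reagents that add atoms: none
Why: Proposed new method: light-driven double C-benzylation of a flavanone by a photogenerated catechol o-quinone methide — 2 is excited at 254 nm, where 3 has its absorption minimum, and water-assisted excited-state proton transfer from its 2-OH to the benzylic OH expels water to give 4 (photodehydration of a 2-hydroxybenzyl alcohol); at pH 6.5 only 3 (7-OH pKa about 7.5; the catechol of 2 about 9.3) is partly ionised, and its 7-phenolate adds through C8 or C6 to the exocyclic CH2 of 4 (phenolate Michael-type C-alkylation, formally a Friedel–Crafts benzylation), tautomerisation re-aromatises both rings to 5 or 6, and the remaining ring-A carbon reacts the same way to give 7; hydration of 4 merely regenerates 2 and O-adducts are themselves photolabile o-hydroxybenzyl ethers, so continued irradiation funnels material into the irreversible C–C products, while 2 and 3 do not react in the dark at 10 °C; no stereocentre is formed, and C2 is carried over from 3 because the chelated 5-OH/C4=O unit (a 2-hydroxyaryl ketone, the UV-stabiliser motif) sheds excitation by ultrafast proton transfer and the cool, slightly acidic medium does not open ring C by retro-oxa-Michael reaction; closest known reactions: photodehydration of 2-hydroxybenzyl alcohols with capture of the o-quinone methide by water, alcohols, amines, thiols or vinyl ethers, and the thermal ZnCl2-mediated 2-hydroxybenzylation of pinocembrin; capture at carbon by a flavanone phenolate, twice on one ring and from a catechol donor, has not to my knowledge been shown.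

## Compound list

1 | 2,3-dihydroxybenzaldehyde | O=Cc1cccc(O)c1O | starting material
2 | 2,3-dihydroxybenzyl alcohol (3-(hydroxymethyl)benzene-1,2-diol) | OCc1cccc(O)c1O | intermediate
3 | (2S)-pinocembrin, (2S)-5,7-dihydroxy-2-phenylchroman-4-one | O=C1C[C@@H](c2ccccc2)Oc2cc(O)cc(O)c21 | starting material
4 | o-quinone methide, 2-hydroxy-6-methylidenecyclohexa-2,4-dien-1-one | C=C1C=CC=C(O)C1=O | intermediate
5 | (2S)-8-(2,3-dihydroxybenzyl)-5,7-dihydroxy-2-phenylchroman-4-one | O=C1C[C@@H](c2ccccc2)Oc2c(Cc3cccc(O)c3O)c(O)cc(O)c21 | intermediate
6 | (2S)-6-(2,3-dihydroxybenzyl)-5,7-dihydroxy-2-phenylchroman-4-one | O=C1C[C@@H](c2ccccc2)Oc2cc(O)c(Cc3cccc(O)c3O)c(O)c21 | intermediate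
7 | (2S)-6,8-bis(2,3-dihydroxybenzyl)-5,7-dihydroxy-2-phenylchroman-4-one | O=C1C[C@@H](c2ccccc2)Oc2c(Cc3cccc(O)c3O)c(O)c(Cc3cccc(O)c3O)c(O)c21 | target

## Step count and risks

Total step count: 2.
Longest linear sequence: 2 steps (1 → 2 → 7); 3 enters in step 2.

Steps most likely to fail (the route has two steps in all, so both are given, the more hazardous first).

Step 2, the proposed new step. The hazards are these:
- Light sharing and C2: 3 and its benzylated products take part of the 254 nm light, so the photon cost is high and slow photoracemisation at C2 cannot be ruled out beforehand. The ee of 7 is checked by chiral HPLC.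
- Donor side reactions: the catechol donor may photo-oxidise, 4 may attack a second molecule of 2, or 4 may tautomerise to 3-methyl-1,2-benzoquinone.
- Conversion: the reaction may stall at 5 and 6, or run on to geminal dibenzylation of ring A.

The fallback uses known chemistry and no light. It is the thermal Lewis-acid Friedel–Crafts o-hydroxybenzylation by which the 2-hydroxybenzyl analogue of the target has been made from pinocembrin. It sets out from 3 and 2 (3 equiv) with anhydrous ZnCl2 (4 equiv) in 1,4-dioxane at 90 °C under argon. It runs through 5 and 6 and comes back to the route at 7. Configurational stability of C2 under these conditions is not established, so ee must be checked here too. This fallback makes no compound outside the list (F0).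

Step 1. The hazards are over-reduction to 3-methylcatechol if the mixture warms (borohydride reduces the o-quinone methide), retention of the product as a catechol borate, acid-promoted self-condensation of 2 during work-up, and air oxidation on storage. The fallback drops the alcohol donor altogether. It sets out from 1: reductive amination (Me2NH 2 M in THF, NaBH(OAc)3, THF, rt) gives the Mannich base 3-[(dimethylamino)methyl]benzene-1,2-diol F1, stored as its hydrochloride. Mannich bases of this kind are an established class of photochemical o-quinone methide precursors (excited-state proton transfer, then loss of the amine). F1 therefore replaces 2 in step 2 under the same irradiation conditions and rejoins the route at 4, and from there at 7.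

Further compounds
F0 | step 2 | none | none
F1 | step 1 | 3-[(dimethylamino)methyl]benzene-1,2-diol | CN(C)Cc1cccc(O)c1O
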